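Late in the red run nothing moves any more: solvolysis product reads 81% at 30.0 s and 79% at 90.0 s, and substrate is down to 3% by 12.0 s. Substrate turns up as target by capture with first nucleophile, as other capture product with second nucleophile, or as solvolysis product.

| flask | substrate | first nucleophile | second nucleophile | temperature | remark | time |
|---|---|---|---|---|---|---|
| red | 0.40 M | 0.24 M | 0.24 M | 106 °C | run made earlier |  |
| violet | 0.40 M | 0.96 M | 0.24 M | 120 °C | run made earlier |  |
| ochre | 0.80 M | 0.48 M | 0.24 M | 106 °C | run made earlier |  |
| birch | 0.40 M | 0.480 M | 0.240 M | 100 °C |  | 2.0 min |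
| cedar | 0.40 M | 0.480 M | 0.240 M | 125 °C |  | 2.0 min |

| run | time / s | solvolysis product / % | other capture product / % | substrate / % | target / % |
|---|---|---|---|---|---|
| red | 12.0 | 76 | 0 | 3 | 14 |
| red | 30.0 | 81 | 7 | 2 | 16 |
| red | 60.0 | 79 | 2 | 2 | 12 |
| red | 90.0 | 79 | 5 | 0 | 17 |
| violet | 10.0 | 63 | 1 | 2 | 39 |
| violet | 20.0 | 58 | 0 | 1 | 37 |
| violet | 30.0 | 59 | 2 | 3 | 37 |
| ochre | 25.0 | 69 | 5 | 2 | 27 |
| ochre | 50.0 | 73 | 5 | 1 | 26 |
| ochre | 80.0 | 71 | 3 | 0 | 28 |
| ochre | 90.0 | 72 | 5 | 2 | 25 |

(readings scatter by 2 percentage points)



1. which of these there is most of at the end, counted by the substrate in it, birch (solvolysis product / target / substrate / other capture product)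
2. which of these there is most of at the end, counted by the substrate in it, cedar (solvolysis product / target / substrate / other capture product)
3. the largest of these amounts at the end, in percent of the substrate charged, birch
4. the largest of these amounts at the end, in percent of the substrate charged, cedar

Which given number must be known well? Time need not be: 2.0 min is ten times the red run's first reading, so the split is read from late amounts. Second nucleophile is charged alike in all runs, and its other capture product reads a small share, 4.44% of solvolysis product in the red run. Substrate charge counts through the depletion of first nucleophile, so [first nucleophile] is taken as its mean over the capture.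

The number that matters is therefore a count of turnovers. Per unit of mean [first nucleophile], target per solvolysis product reads 0.890 L mol⁻¹ in red and 0.994 L mol⁻¹ in ochre, mean 0.942 L mol⁻¹. Violet reads lower than that, 0.710 L mol⁻¹, and violet is the hotter run, so the ratio is taken to fall with temperature. Geometric extrapolation from the mean temperature of red and ochre gives 1.06 L mol⁻¹ for birch, the selectivity factor S: capture turnovers per solvolysis turnover at unit [first nucleophile]. Cedar gets 0.641 L mol⁻¹. My own reckoning, solvolysis product as one over one plus S times mean [first nucleophile] plus the side share, gives 67.3% for birch and 75.6% for cedar.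

The forecast, a little apart from these, says solvolysis product at 66% for birch and solvolysis product at 77% for cedar: “Capture therefore loses ground as temperature rises.”

The flask gives solvolysis product at 64.7% in birch and solvolysis product at 74.8% in cedar.

    first nucleophile + intermediate → target (k = 270 L mol⁻¹ s⁻¹, Ea = 37.0 kJ mol⁻¹)
    target → over-reaction product (k = 8.80 × 10⁻⁵ s⁻¹, Ea = 123 kJ mol⁻¹)
    intermediate → solvolysis product (k = 230 s⁻¹, Ea = 64.0 kJ mol⁻¹)
    substrate → intermediate (k = 0.150 s⁻¹, Ea = 84.0 kJ mol⁻¹)
    second nucleophile + intermediate → other capture product (k = 59.0 L mol⁻¹ s⁻¹, Ea = 45.0 kJ mol⁻¹)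
    (constants at 100 °C)

Cedar holds more solvolysis product than birch because of its temperature: without that difference it holds 64.7%, not 74.8%. In birch, 1.06 L mol⁻¹ times the mean [first nucleophile] of 0.417 M counts 0.442 capture turnovers per solvolysis turnover, and the flask's target over solvolysis product is 0.481. A neighbour of birch with 1.9 M of first nucleophile has a mean of 1.77 M, so the same S counts 1.88 and gives 34.2% of solvolysis product. That flask holds 31.9%.

The runs are simulated for substances that don't exist; scatter was added.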